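**Retrosynthetic overview**
1. Target 27 is taken back, through removal of the MOM and triisopropylsilyl groups, to flavone 22 without the C3 oxygen; the C3–OH comes from C3 lithiation–borylation–oxidation.
2. Ring C is opened at O1–C2 to the ortho-hydroxyaryl ynone 20 (amine-mediated 6-endo closure in the forward direction).
3. Key disconnection: C4a–C4 and O1–C8a are cut together, giving the C4a≡C8a aryne of ring A (from silyl triflate 8) and the ring B propiolic acid 18. The feature that allows this: C4a and C8a are adjacent ring A carbons carrying C4 and O1, and the C5 methoxy group sits next to C4a, the pattern of a 3-alkoxyaryne that steers oxygen to C8a.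
4. 8 comes from 4-hydroxy-2,3-dimethoxybenzaldehyde 1 (MOM, Baeyer–Villiger, ortho-bromination, retro-Brook/triflation); 18 comes from arylacetic acid 9 (Weinreb amide, isopropenyl ketone, CBS reduction for the (R) carbinol, silylation, Sonogashira, carboxylation).
5. Ring order: rings A and B are bought as benzenes; ring C is the only ring formed (step 12).

Key step: step 11

Remark: flavone numbering (O1, C2, C3, C4, C4a, C5–C8, C8a) is used at every stage; the carbinol centre read from the target is (R); 1, 9, 11 (THF solution) and 15 are taken as purchasable.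

**Route**

Step 1
Reactants: 1 4-hydroxy-2,3-dimethoxybenzaldehyde
Product: 2 2,3-dimethoxy-4-(methoxymethoxy)benzaldehyde
Conditions: MOMCl, iPr2NEt, CH2Cl2, 0 °C→rt
Reagents that add atoms: chloromethyl methyl ether, COCCl
Why: Williamson-type O-alkylation of the acidic para-formyl phenol with the α-chloro ether gives an acetal that is inert to the fluoride, organolithium and amide-base steps ahead.

Step 2
Reactants: 2 2,3-dimethoxy-4-(methoxymethoxy)benzaldehyde
Product: 4 2,3-dimethoxy-4-(methoxymethoxy)phenol, via aryl formate 3 (not isolated)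
Conditions: mCPBA, CH2Cl2, 0 °C→rt; aq. NaHCO3/Na2S2O3 wash; K2CO3 (cat.), MeOH, rt
Reagents that add atoms: meta-chloroperbenzoic acid, O=C(OO)c1cccc(Cl)c1
Why: Baeyer–Villiger (Dakin-type) oxidation, in which the electron-rich 2,4-dioxygenated aryl group migrates in preference to hydride, gives the aryl formate, which mild base in methanol transesterifies without touching the MOM acetal.

Step 3
Reactants: 4 2,3-dimethoxy-4-(methoxymethoxy)phenol
Product: 5 6-bromo-2,3-dimethoxy-4-(methoxymethoxy)phenol
Conditions: NBS, iPr2NH (cat.), CH2Cl2, 0 °C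
Reagents that add atoms: N-bromosuccinimide, O=C1CCC(=O)N1Br
Why: Electrophilic aromatic bromination with amine-assisted delivery ortho to the free hydroxyl; the other ortho position and the para position are substituted, and the free phenol should outweigh the MOM ether that activates C5.

Step 4
Reactants: 5 6-bromo-2,3-dimethoxy-4-(methoxymethoxy)phenol
Product: 8 2,3-dimethoxy-4-(methoxymethoxy)-6-(trimethylsilyl)phenyl trifluoromethanesulfonate, via O-trimethylsilyl ether 6 (not isolated), via lithium 2-silylphenoxide 7 (not isolated)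
Conditions: HMDS, THF, 65 °C, then evaporation; n-BuLi, THF, −100→−78 °C; Tf2O, −100 °C→rt
Reagents that add atoms: hexamethyldisilazane, C[Si](C)(C)N[Si](C)(C)C; trifluoromethanesulfonic anhydride, O=S(=O)(OS(=O)(=O)C(F)(F)F)C(F)(F)F
Why: O-Silylation, bromine–lithium exchange and anionic 1,3-O→C silyl migration (retro-Brook rearrangement) give the lithium ortho-silylphenoxide, which triflic anhydride traps on oxygen, the standard entry to ortho-silylaryl triflates.

Step 5
Reactants: 9 2-(5-bromo-2-methoxyphenyl)acetic acid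
Product: 10 2-(5-bromo-2-methoxyphenyl)-N-methoxy-N-methylacetamide
Conditions: MeNH(OMe)·HCl, EDC·HCl, N-methylmorpholine, CH2Cl2, 0 °C→rt
Reagents that add atoms: N,O-dimethylhydroxylamine hydrochloride, CNOC.Cl
Why: Carbodiimide-mediated amidation gives the Weinreb amide, which allows a single addition of the alkenyl Grignard reagent.

Step 6
Reactants: 10 2-(5-bromo-2-methoxyphenyl)-N-methoxy-N-methylacetamide; 11 isopropenylmagnesium bromide
Product: 12 1-(5-bromo-2-methoxyphenyl)-3-methylbut-3-en-2-one
Conditions: THF, −20→0 °C; inverse quench into cold 1 M HCl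
Reagents that add atoms: none
Why: Weinreb ketone synthesis: the magnesium-chelated tetrahedral adduct persists until the cold acidic inverse quench, so neither over-addition nor conjugate addition of the liberated amine to the enone should interfere.

Step 7
Reactants: 12 1-(5-bromo-2-methoxyphenyl)-3-methylbut-3-en-2-one
Product: 13 (R)-1-(5-bromo-2-methoxyphenyl)-3-methylbut-3-en-2-ol
Conditions: (S)-2-methyl-CBS-oxazaborolidine (0.2 equiv), catecholborane, toluene, −78 °C
Reagents that add atoms: none
Why: Corey–Bakshi–Shibata reduction: the ketone binds the ring boron through the lone pair syn to the smaller ArCH2 group, the α-branched isopropenyl group takes the large-substituent position, and hydride transfer to that face sets the (R) carbinol centre (same sense as acetophenone to (R)-1-phenylethanol with the (S) catalyst); catecholborane at −78 °C should leave the alkene alone.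

Step 8
Reactants: 13 (R)-1-(5-bromo-2-methoxyphenyl)-3-methylbut-3-en-2-ol
Product: 14 (R)-{[1-(5-bromo-2-methoxyphenyl)-3-methylbut-3-en-2-yl]oxy}triisopropylsilane
Conditions: TIPSOTf, 2,6-lutidine, CH2Cl2, 0 °C→rt
Reagents that add atoms: triisopropylsilyl trifluoromethanesulfonate, CC(C)[Si](OS(=O)(=O)C(F)(F)F)(C(C)C)C(C)C
Why: Silylation of the hindered secondary allylic alcohol with a silyl triflate and a hindered base; the triisopropylsilyl ether is chosen because it resists MeLi, LiN(iPr)2 and sparingly soluble CsF better than smaller silyl ethers.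

Step 9
Reactants: 14 (R)-{[1-(5-bromo-2-methoxyphenyl)-3-methylbut-3-en-2-yl]oxy}triisopropylsilane; 15 ethynyltrimethylsilane
Product: 16 (R)-triisopropyl[(1-{2-methoxy-5-[(trimethylsilyl)ethynyl]phenyl}-3-methylbut-3-en-2-yl)oxy]silane
Conditions: PdCl2(PPh3)2 (cat.), CuI (cat.), Et3N, THF, 70 °C, sealed tube
Reagents that add atoms: none
Why: Sonogashira coupling of the aryl bromide with the terminal alkyne; silyl ether, alkene and methyl ether are inert to the palladium–copper system.

Step 10
Reactants: 16 (R)-triisopropyl[(1-{2-methoxy-5-[(trimethylsilyl)ethynyl]phenyl}-3-methylbut-3-en-2-yl)oxy]silane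
Product: 18 (R)-3-{4-methoxy-3-[3-methyl-2-(triisopropylsilyloxy)but-3-enyl]phenyl}propiolic acid, via lithium acetylide 17 (not isolated)
Conditions: MeLi·LiBr, THF, 0 °C→rt; CO2 (g), −78 °C→rt; cold 1 M HCl
Reagents that add atoms: carbon dioxide, O=C=O
Why: Methyllithium cleaves the alkynyl C–Si bond to the lithium acetylide (tetramethylsilane leaves), and carboxylation with CO2 then gives the propiolic acid in the same flask.

Step 11
Reactants: 8 2,3-dimethoxy-4-(methoxymethoxy)-6-(trimethylsilyl)phenyl trifluoromethanesulfonate; 18 (R)-3-{4-methoxy-3-[3-methyl-2-(triisopropylsilyloxy)but-3-enyl]phenyl}propiolic acid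
Product: 20 (R)-1-[6-hydroxy-2,3-dimethoxy-4-(methoxymethoxy)phenyl]-3-{4-methoxy-3-[3-methyl-2-(triisopropylsilyloxy)but-3-enyl]phenyl}prop-2-yn-1-one, via aryne 19 (not isolated)
Conditions: 8 (1.5 equiv), CsF (4 equiv), THF, 100 °C, sealed tube
Reagents that add atoms: none
Why: Fluoride attack on silicon and loss of triflate give aryne 19 (C4a≡C8a of ring A), to which the cesium carboxylate of 18 adds through oxygen; the aryl anion then attacks the ester carbonyl in a four-membered (4-exo-trig) closure and the benzoxetene alkoxide opens to the ketone phenoxide, a net insertion of the aryne into the acyl C–O σ-bond. The closest known reaction type is the fluoride-induced C–O insertion of arynes into carboxylic acids that gives ortho-hydroxyaryl ketones, a relative of the anionic Fries shift. No ring is closed and no stereocentre is formed; O1–C8a and C4a–C4 are the two new skeletal bonds. The selectivity needed is regiochemical: the C5 methoxy group next to one aryne carbon withdraws inductively and distorts the aryne, so the nucleophile adds to the distal carbon C8a and the charge develops at C4a beside the methoxy group, and precursor 8 can give only this one aryne. Acyl transfer must outrun protonation of the aryl anion, which the aprotic medium and excess CsF (the acid proton is held as bifluoride) favour, and the MOM acetal and the hindered silyl ether should tolerate the sparingly soluble fluoride. Any ynone phenoxide that goes on to close 6-endo under these conditions is flavone 22, the product of step 12, so the crude mixture can be taken forward.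

Step 12
Reactants: 20 (R)-1-[6-hydroxy-2,3-dimethoxy-4-(methoxymethoxy)phenyl]-3-{4-methoxy-3-[3-methyl-2-(triisopropylsilyloxy)but-3-enyl]phenyl}prop-2-yn-1-one
Product: 22 5,6-dimethoxy-7-(methoxymethoxy)-2-{4-methoxy-3-[(2R)-3-methyl-2-(triisopropylsilyloxy)but-3-enyl]phenyl}-4H-chromen-4-one, via β-diethylamino enone 21 (not isolated)
Conditions: Et2NH, EtOH, rt→60 °C
Reagents that add atoms: none
Why: Aza-Michael addition of diethylamine gives the β-amino enone, whose phenol then attacks C2 and expels the amine (addition–elimination, net 6-endo closure of ring C), which avoids the 5-exo aurone pathway open to the free phenoxide.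

Step 13
Reactants: 22 5,6-dimethoxy-7-(methoxymethoxy)-2-{4-methoxy-3-[(2R)-3-methyl-2-(triisopropylsilyloxy)but-3-enyl]phenyl}-4H-chromen-4-one
Product: 25 3-hydroxy-5,6-dimethoxy-7-(methoxymethoxy)-2-{4-methoxy-3-[(2R)-3-methyl-2-(triisopropylsilyloxy)but-3-enyl]phenyl}-4H-chromen-4-one, via 3-lithioflavone 23 (not isolated), via dimethyl flavon-3-ylboronate 24 (not isolated)
Conditions: LiN(iPr)2, THF, −78 °C; B(OMe)3, −78→0 °C; AcOH, 30% aq. H2O2, 0 °C→rt
Reagents that add atoms: hydrogen peroxide, OO
Why: Carbonyl-assisted deprotonation of the flavone at C3, borylation of the 3-lithio species and oxidative C–B to C–O migration with peroxide is an established flavone-to-flavonol sequence; acidic peroxide at 0 °C should leave the isolated alkene, the MOM acetal and the silyl ether untouched.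

Step 14
Reactants: 25 3-hydroxy-5,6-dimethoxy-7-(methoxymethoxy)-2-{4-methoxy-3-[(2R)-3-methyl-2-(triisopropylsilyloxy)but-3-enyl]phenyl}-4H-chromen-4-one
Product: 26 3-hydroxy-2-{3-[(2R)-2-hydroxy-3-methylbut-3-enyl]-4-methoxyphenyl}-5,6-dimethoxy-7-(methoxymethoxy)-4H-chromen-4-one
Conditions: Bu4NF, THF, 0 °C→rt; aqueous work-up
Reagents that add atoms: none
Why: Fluoride-induced Si–O cleavage of the secondary silyl ether; the MOM acetal is stable to Bu4NF and the flavonol is only deprotonated and reprotonated on work-up.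

Step 15
Reactants: 26 3-hydroxy-2-{3-[(2R)-2-hydroxy-3-methylbut-3-enyl]-4-methoxyphenyl}-5,6-dimethoxy-7-(methoxymethoxy)-4H-chromen-4-one
Product: 27 3,7-dihydroxy-2-{3-[(2R)-2-hydroxy-3-methylbut-3-enyl]-4-methoxyphenyl}-5,6-dimethoxy-4H-chromen-4-one
Conditions: HCl (0.5 M in MeOH), rt
Reagents that add atoms: none
Why: Acid-catalysed acetal exchange with methanol frees the C7 phenol; the electron-poor 7-aryloxy group leaves readily, so dilute acid at room temperature should suffice and spare the isopropenyl carbinol, whose stereocentre is not touched.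

**Compound list**
1 | 4-hydroxy-2,3-dimethoxybenzaldehyde | COc1c(O)ccc(C=O)c1OC | starting material
2 | 2,3-dimethoxy-4-(methoxymethoxy)benzaldehyde | COCOc1ccc(C=O)c(OC)c1OC | intermediate
3 | 2,3-dimethoxy-4-(methoxymethoxy)phenyl formate | COCOc1ccc(OC=O)c(OC)c1OC | intermediate
4 | 2,3-dimethoxy-4-(methoxymethoxy)phenol | COCOc1ccc(O)c(OC)c1OC | intermediate
5 | 6-bromo-2,3-dimethoxy-4-(methoxymethoxy)phenol | COCOc1cc(Br)c(O)c(OC)c1OC | intermediate
6 | [6-bromo-2,3-dimethoxy-4-(methoxymethoxy)phenoxy]trimethylsilane | COCOc1cc(Br)c(O[Si](C)(C)C)c(OC)c1OC | intermediate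
7 | lithium 2,3-dimethoxy-4-(methoxymethoxy)-6-(trimethylsilyl)phenoxide | COCOc1cc([Si](C)(C)C)c(O[Li])c(OC)c1OC | intermediate
8 | 2,3-dimethoxy-4-(methoxymethoxy)-6-(trimethylsilyl)phenyl trifluoromethanesulfonate | COCOc1cc([Si](C)(C)C)c(OS(=O)(=O)C(F)(F)F)c(OC)c1OC | intermediate
9 | 2-(5-bromo-2-methoxyphenyl)acetic acid | COc1ccc(Br)cc1CC(=O)O | starting material
10 | 2-(5-bromo-2-methoxyphenyl)-N-methoxy-N-methylacetamide | COc1ccc(Br)cc1CC(=O)N(C)OC | intermediate
11 | isopropenylmagnesium bromide | C=C(C)[Mg]Br | starting material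
12 | 1-(5-bromo-2-methoxyphenyl)-3-methylbut-3-en-2-one | C=C(C)C(=O)Cc1cc(Br)ccc1OC | intermediate
13 | (R)-1-(5-bromo-2-methoxyphenyl)-3-methylbut-3-en-2-ol | C=C(C)[C@H](O)Cc1cc(Br)ccc1OC | intermediate
14 | (R)-{[1-(5-bromo-2-methoxyphenyl)-3-methylbut-3-en-2-yl]oxy}triisopropylsilane | C=C(C)[C@H](O[Si](C(C)C)(C(C)C)C(C)C)Cc1cc(Br)ccc1OC | intermediate
15 | ethynyltrimethylsilane | C#C[Si](C)(C)C | starting material
16 | (R)-triisopropyl[(1-{2-methoxy-5-[(trimethylsilyl)ethynyl]phenyl}-3-methylbut-3-en-2-yl)oxy]silane | C=C(C)[C@H](O[Si](C(C)C)(C(C)C)C(C)C)Cc1cc(C#C[Si](C)(C)C)ccc1OC | intermediate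
17 | lithium {4-methoxy-3-[(2R)-3-methyl-2-(triisopropylsilyloxy)but-3-enyl]phenyl}acetylide | C=C(C)[C@H](O[Si](C(C)C)(C(C)C)C(C)C)Cc1cc(C#C[Li])ccc1OC | intermediate
18 | (R)-3-{4-methoxy-3-[3-methyl-2-(triisopropylsilyloxy)but-3-enyl]phenyl}propiolic acid | C=C(C)[C@H](O[Si](C(C)C)(C(C)C)C(C)C)Cc1cc(C#CC(=O)O)ccc1OC | intermediate
19 | 3,4-dimethoxy-5-(methoxymethoxy)benzyne | COCOC1=CC#CC(OC)=C1OC | intermediate
20 | (R)-1-[6-hydroxy-2,3-dimethoxy-4-(methoxymethoxy)phenyl]-3-{4-methoxy-3-[3-methyl-2-(triisopropylsilyloxy)but-3-enyl]phenyl}prop-2-yn-1-one | C=C(C)[C@H](O[Si](C(C)C)(C(C)C)C(C)C)Cc1cc(C#CC(=O)c2c(O)cc(OCOC)c(OC)c2OC)ccc1OC | intermediate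
21 | (E)-3-(diethylamino)-1-[6-hydroxy-2,3-dimethoxy-4-(methoxymethoxy)phenyl]-3-{4-methoxy-3-[(2R)-3-methyl-2-(triisopropylsilyloxy)but-3-enyl]phenyl}prop-2-en-1-one | C=C(C)[C@H](O[Si](C(C)C)(C(C)C)C(C)C)Cc1cc(/C(=C\C(=O)c2c(O)cc(OCOC)c(OC)c2OC)N(CC)CC)ccc1OC | intermediate
22 | 5,6-dimethoxy-7-(methoxymethoxy)-2-{4-methoxy-3-[(2R)-3-methyl-2-(triisopropylsilyloxy)but-3-enyl]phenyl}-4H-chromen-4-one | C=C(C)[C@H](O[Si](C(C)C)(C(C)C)C(C)C)Cc1cc(-c2cc(=O)c3c(OC)c(OC)c(OCOC)cc3o2)ccc1OC | intermediate
23 | 3-lithio derivative of flavone 22 | C=C(C)[C@H](O[Si](C(C)C)(C(C)C)C(C)C)Cc1cc(-c2oc3cc(OCOC)c(OC)c(OC)c3c(=O)c2[Li])ccc1OC | intermediate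
24 | dimethyl (flavon-3-yl)boronate of 22 | C=C(C)[C@H](O[Si](C(C)C)(C(C)C)C(C)C)Cc1cc(-c2oc3cc(OCOC)c(OC)c(OC)c3c(=O)c2B(OC)OC)ccc1OC | intermediate
25 | 3-hydroxy-5,6-dimethoxy-7-(methoxymethoxy)-2-{4-methoxy-3-[(2R)-3-methyl-2-(triisopropylsilyloxy)but-3-enyl]phenyl}-4H-chromen-4-one | C=C(C)[C@H](O[Si](C(C)C)(C(C)C)C(C)C)Cc1cc(-c2oc3cc(OCOC)c(OC)c(OC)c3c(=O)c2O)ccc1OC | intermediate
26 | 3-hydroxy-2-{3-[(2R)-2-hydroxy-3-methylbut-3-enyl]-4-methoxyphenyl}-5,6-dimethoxy-7-(methoxymethoxy)-4H-chromen-4-one | C=C(C)[C@H](O)Cc1cc(-c2oc3cc(OCOC)c(OC)c(OC)c3c(=O)c2O)ccc1OC | intermediate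
27 | 3,7-dihydroxy-2-{3-[(2R)-2-hydroxy-3-methylbut-3-enyl]-4-methoxyphenyl}-5,6-dimethoxy-4H-chromen-4-one | C=C(C)[C@H](O)Cc1cc(-c2oc3cc(O)c(OC)c(OC)c3c(=O)c2O)ccc1OC | target

**Step count**
Total: 15 steps. Longest linear sequence: 11 steps (steps 5–15, from 9).

**Steps most likely to fail**

Step 11. The aryl anion may be protonated before the acyl shift (O-arylation instead of insertion), the cesium arylpropiolate may lose CO2 at the temperature needed to form the aryne, or fluoride may trigger 5-exo closure of the ynone phenoxide or silyl ether cleavage. The fallback sets out from triflate 8 and silylalkyne 16 and comes back at ynone 20. Aryne 19 is generated from 8 with CsF in DMF, so that it inserts into the formamide C=O bond under the same polarity control (oxygen to C8a, formyl carbon to C4a). Aqueous work-up hydrolyses the adduct to 6-hydroxy-2,3-dimethoxy-4-(methoxymethoxy)benzaldehyde F1. TBSCl and imidazole in DMF give 6-(tert-butyldimethylsilyloxy)-2,3-dimethoxy-4-(methoxymethoxy)benzaldehyde F2. Lithium acetylide 17, made from 16 with MeLi·LiBr, adds at −78 °C to give the propargylic alcohol F3 as both carbinol epimers. MnO2 in CH2Cl2 oxidises it to the ynone silyl ether F4, and Bu4NF buffered with AcOH at 0 °C removes only the aryl silyl group to give 20.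

Step 13. Deprotonation may compete at C8 (flanked by O1 and the MOM ether), the amide base may add at C2 with ring opening, or the 3-lithio species may condense with unreacted flavone. The fallback sets out from ynone 20 and comes back at flavonol 25. One equivalent of Et2NH in CH2Cl2 at 0 °C converts 20 into enaminone 21, which is intercepted before it cyclises with one equivalent of iodine: the enamine α-carbon (the future C3) is iodinated and the phenol closes ring C with loss of diethylamine, giving the 3-iodoflavone F5. Iodine–magnesium exchange with iPrMgCl·LiCl at −40 °C gives the 3-magnesioflavone F6, which B(OMe)3 converts into boronate 24; H2O2/AcOH then gives 25. The metal is thus placed by exchange, not by deprotonation.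

Step 7. Facial discrimination between the benzylic CH2 and isopropenyl groups may be too low, or the borane may hydroborate the alkene. The fallback sets out from enone 12 and comes back at alcohol 13. Luche reduction (NaBH4, CeCl3·7H2O, MeOH, −40 °C) gives racemic 1-(5-bromo-2-methoxyphenyl)-3-methylbut-3-en-2-ol F7. Sharpless kinetic resolution (Ti(OiPr)4, L-(+)-diisopropyl tartrate, t-BuOOH (0.6 equiv), 4 Å molecular sieves, CH2Cl2, −20 °C) should epoxidise the (S) enantiomer to the erythro epoxy alcohol (1S)-2-(5-bromo-2-methoxyphenyl)-1-[(2R)-2-methyloxiran-2-yl]ethan-1-ol F8 and leave (R)-alcohol 13 to be recovered.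

**Further compounds**
F1 | step 11 | 6-hydroxy-2,3-dimethoxy-4-(methoxymethoxy)benzaldehyde | COCOc1cc(O)c(C=O)c(OC)c1OC
F2 | step 11 | 6-(tert-butyldimethylsilyloxy)-2,3-dimethoxy-4-(methoxymethoxy)benzaldehyde | COCOc1cc(O[Si](C)(C)C(C)(C)C)c(C=O)c(OC)c1OC
F3 | step 11 | 1-[6-(tert-butyldimethylsilyloxy)-2,3-dimethoxy-4-(methoxymethoxy)phenyl]-3-{4-methoxy-3-[(2R)-3-methyl-2-(triisopropylsilyloxy)but-3-enyl]phenyl}prop-2-yn-1-ol (both carbinol epimers) | C=C(C)[C@H](O[Si](C(C)C)(C(C)C)C(C)C)Cc1cc(C#CC(O)c2c(O[Si](C)(C)C(C)(C)C)cc(OCOC)c(OC)c2OC)ccc1OC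
F4 | step 11 | 1-[6-(tert-butyldimethylsilyloxy)-2,3-dimethoxy-4-(methoxymethoxy)phenyl]-3-{4-methoxy-3-[(2R)-3-methyl-2-(triisopropylsilyloxy)but-3-enyl]phenyl}prop-2-yn-1-one | C=C(C)[C@H](O[Si](C(C)C)(C(C)C)C(C)C)Cc1cc(C#CC(=O)c2c(O[Si](C)(C)C(C)(C)C)cc(OCOC)c(OC)c2OC)ccc1OC
F5 | step 13 | 3-iodo-5,6-dimethoxy-7-(methoxymethoxy)-2-{4-methoxy-3-[(2R)-3-methyl-2-(triisopropylsilyloxy)but-3-enyl]phenyl}-4H-chromen-4-one | C=C(C)[C@H](O[Si](C(C)C)(C(C)C)C(C)C)Cc1cc(-c2oc3cc(OCOC)c(OC)c(OC)c3c(=O)c2I)ccc1OC
F6 | step 13 | 3-(chloromagnesio) derivative of flavone 22 | C=C(C)[C@H](O[Si](C(C)C)(C(C)C)C(C)C)Cc1cc(-c2oc3cc(OCOC)c(OC)c(OC)c3c(=O)c2[Mg]Cl)ccc1OC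
F7 | step 7 | racemic 1-(5-bromo-2-methoxyphenyl)-3-methylbut-3-en-2-ol | C=C(C)C(O)Cc1cc(Br)ccc1OC
F8 | step 7 | (1S)-2-(5-bromo-2-methoxyphenyl)-1-[(2R)-2-methyloxiran-2-yl]ethan-1-ol | C[C@@]1(CO1)[C@@H](O)Cc1cc(Br)ccc1OC
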